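**Retrosynthetic overview**

1. Last bond: carbinol C–alkenyl C, by Nozaki–Hiyama–Kishi union of ring-A aldehyde 6 with ring-B alkenyl iodide 16; the carbinol centre follows from C1′ of ring A by Felkin–Anh control.
2. Ring A: 6 comes from a [3,3] ring contraction of dihydropyran 5. Enabling feature: with the carbinol carbon at the aldehyde level, it forms a γ,δ-unsaturated carbonyl array with C1′, the quaternary C2′ and C3′=C4′ of ring A. C4′ is tied back to C1′ through C5′ and C6′(=CH2), so the allyl vinyl ether can be closed over oxygen as a temporary six-membered ring (O–C4′ in place of C1′–C2′).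
3. 5 comes from pyranone 4, made by catalytic asymmetric hetero-Diels–Alder reaction of Danishefsky's diene 1 with prenal 2. This one catalytic C–O stereocentre is traded for C1′ and then relayed to the carbinol.
4. Ring B is bought as cyclohexane 7. C4 is set by enantiotopic-group-selective deprotonation; C2–Br and C1(OH)Me follow by substrate control (α-bromination, methyl addition trans to Br).
5. Ring order: ring B purchased; dihydropyran (temporary, step 1); ring A, the only carbocycle closed, last (step 3).

Key step: step 3

Remark (assumption): the sense of induction in the two reagent-controlled steps (1 and 7) is taken by analogy with the closest known substrates. Both antipodes of BINOL and of the amide base are available, so a reversed sense would change only the antipode used.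

**Route**

Step 1
Reactants: 1 Danishefsky's diene, (E)-1-methoxy-3-(trimethylsilyloxy)buta-1,3-diene; 2 3-methylbut-2-enal (prenal)
Product: 4 (2S)-2-(2-methylprop-1-en-1-yl)-2,3-dihydro-4H-pyran-4-one, via silyl aldol adduct 3 (not isolated)
Conditions: Ti(OiPr)4 (10 mol%), (S)-BINOL (20 mol%), 4 Å MS, Et2O, −20 °C; then CF3CO2H (cat.), CH2Cl2, 0 °C
Reagents that add atoms: none
Why: Catalytic enantioselective hetero-Diels–Alder reaction in its Mukaiyama-aldol/cyclocondensation form: the BINOL–Ti Lewis acid binds prenal, the diene terminus adds 1,2 to one carbonyl face and sets C2 (S), and acid then closes 3 by oxa-Michael addition with loss of the methoxy and silyl groups.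

Step 2
Reactants: 4 (2S)-2-(2-methylprop-1-en-1-yl)-2,3-dihydro-4H-pyran-4-one
Product: 5 (2S)-4-methylidene-2-(2-methylprop-1-en-1-yl)-3,4-dihydro-2H-pyran
Conditions: Cp2TiMe2 (2.5 equiv), PhMe–THF, 65 °C, dark; filtration through basic Al2O3, kept as PhMe solution
Reagents that add atoms: dimethyltitanocene (Petasis reagent), C[Ti](C)(C1C=CC=C1)C1C=CC=C1
Why: Petasis methylenation: the thermally generated titanium carbene adds across the vinylogous-ester C=O ([2+2]/retro-[2+2]) under neutral, non-basic conditions, so neither 1,4-addition at C6 nor ionisation of the allylic C2–O bond should intervene and C2 is untouched.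

Step 3
Reactants: 5 (2S)-4-methylidene-2-(2-methylprop-1-en-1-yl)-3,4-dihydro-2H-pyran
Product: 6 (1R)-2,2-dimethyl-6-methylidenecyclohex-3-ene-1-carbaldehyde
Conditions: PhMe (0.05 M, degassed), 2,6-di-tert-butyl-4-methylpyridine (5 mol%), 170 °C, sealed base-washed tube; used as PhMe solution
Reagents that add atoms: none
Why: Concerted [3,3]-sigmatropic (Claisen) rearrangement of the allyl vinyl ether C5=C6–O1–C2–CH=CMe2 held inside the dihydropyran: O1–C2 breaks as C5 bonds to the CMe2 terminus and C6–O1 becomes the aldehyde. The closest known reaction type is the thermal rearrangement of 2-alkenyl-3,4-dihydro-2H-pyrans to 4-formylcyclohexenes (dihydropyran Claisen ring contraction). The carbocycle closes sigmatropically through the only accessible boat-like transition state, exchanging the oxacycle for the cyclohexene; the new ring bond is C1–C2 (to the quaternary carbon) and the ring alkene is necessarily cis because its two substituents were already joined through C3–C4–C5 of the pyran. The one new stereocentre, C1 (R), is set by C2 (S) of 5, which is destroyed in exchange (1,3-chirality transfer), since the prenyl arm can reach C5 only on the face of the heterocycle that carries it. The step needs the concerted shift to outrun C2–O heterolysis (formal [1,3] shift, loss of chirality transfer) and the β,γ-unsaturated aldehyde to stay unconjugated and unepimerised; a non-polar solvent, base-washed glass and a hindered pyridine should secure this, and the donors at both termini (gem-dimethyl, methylidene-conjugated enol ether) should lower the temperature relative to the parent system.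

Step 4
Reactants: 7 1,4-dioxaspiro[4.5]decane-8-carbaldehyde
Product: 8 8-ethynyl-1,4-dioxaspiro[4.5]decane
Conditions: Ohira–Bestmann reagent, K2CO3, MeOH, 0 °C → rt
Reagents that add atoms: dimethyl (1-diazo-2-oxopropyl)phosphonate, CC(=O)C(=[N+]=[N-])P(=O)(OC)OC
Why: Ohira–Bestmann (Seyferth–Gilbert) homologation: methanolysis of the reagent gives the diazomethylphosphonate anion, which converts the aldehyde into the terminal alkyne under carbonate conditions that leave the ketal intact.

Step 5
Reactants: 8 8-ethynyl-1,4-dioxaspiro[4.5]decane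
Product: 10 8-[(1E)-1-iodoprop-1-en-2-yl]-1,4-dioxaspiro[4.5]decane, via alkenylalane 9 (not isolated)
Conditions: Me3Al (2 equiv), Cp2ZrCl2 (20 mol%), CH2Cl2, 0 °C; then I2, THF, −30 → 0 °C
Reagents that add atoms: trimethylaluminium, C[Al](C)C; iodine, II
Why: Negishi zirconium-catalysed carboalumination: syn addition of Me–Al across the terminal alkyne puts methyl on the internal carbon, and iodinolysis of the alkenylalane with retention fixes the E trisubstituted iodoalkene.

Step 6
Reactants: 10 8-[(1E)-1-iodoprop-1-en-2-yl]-1,4-dioxaspiro[4.5]decane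
Product: 11 4-[(1E)-1-iodoprop-1-en-2-yl]cyclohexan-1-one
Conditions: 1 M HCl, THF, rt
Reagents that add atoms: water, O
Why: Acid-catalysed ketal hydrolysis, to which the iodoalkene is inert.

Step 7
Reactants: 11 4-[(1E)-1-iodoprop-1-en-2-yl]cyclohexan-1-one
Product: 13 {[(4S)-4-[(1E)-1-iodoprop-1-en-2-yl]cyclohex-1-en-1-yl]oxy}trimethylsilane, via lithium enolate 12 (not isolated)
Conditions: (R,R)-bis(1-phenylethyl)amine, n-BuLi, Me3SiCl (in situ quench), THF, −100 → −78 °C
Reagents that add atoms: chlorotrimethylsilane, C[Si](C)(C)Cl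
Why: Enantiotopic-group-selective deprotonation of a 4-substituted cyclohexanone by a C2-symmetric chiral lithium amide with internal silyl quench: removal of one of the two enantiotopic axial α-protons places the enol double bond on one arm and thereby makes C4 a stereocentre (S).

Step 8
Reactants: 13 {[(4S)-4-[(1E)-1-iodoprop-1-en-2-yl]cyclohex-1-en-1-yl]oxy}trimethylsilane
Product: 15 (2S,4S)-2-bromo-4-[(1E)-1-iodoprop-1-en-2-yl]cyclohexan-1-one (cis), via trans-bromoketone 14 (not isolated)
Conditions: NBS, THF, −78 → 0 °C; then LiBr, acetone, rt; chromatography, trans epimer resubmitted to LiBr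
Reagents that add atoms: N-bromosuccinimide, BrN1C(=O)CCC1=O
Why: Electrophilic α-bromination of a silyl enol ether is regiospecific, so bromine lands on the arm chosen in step 7; axial attack should give mainly the trans bromide, and bromide exchange (SN2 at the α-keto carbon, no enolisation and so no α→α′ migration) should equilibrate C2 alone towards the diequatorial cis epimer.

Step 9
Reactants: 15 (2S,4S)-2-bromo-4-[(1E)-1-iodoprop-1-en-2-yl]cyclohexan-1-one
Product: 16 (1R,2S,4S)-2-bromo-4-[(1E)-1-iodoprop-1-en-2-yl]-1-methylcyclohexan-1-ol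
Conditions: MeTi(OiPr)3 (2 equiv, from MeLi + ClTi(OiPr)3), Et2O, −30 °C → rt; aq. NH4F
Reagents that add atoms: methyllithium, [Li]C (methyl source), used as methyltitanium triisopropoxide, C[Ti](OC(C)C)(OC(C)C)OC(C)C
Why: 1,2-Addition of a non-basic methyl organometallic to an α-bromoketone (the classical route to cis-halohydrins): methyl enters trans to bromine both by equatorial attack on the diequatorial chair (favoured for the bulky titanium reagent) and by attack anti to C–Br on the diaxial chair (polar Felkin–Anh), which should give the axial tertiary alcohol cis to Br and to the side chain.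

Step 10
Reactants: 6 (1R)-2,2-dimethyl-6-methylidenecyclohex-3-ene-1-carbaldehyde; 16 (1R,2S,4S)-2-bromo-4-[(1E)-1-iodoprop-1-en-2-yl]-1-methylcyclohexan-1-ol
Product: 18 (1R,2S,4S)-2-bromo-4-{(2E,4R)-4-[(1R)-2,2-dimethyl-6-methylidenecyclohex-3-en-1-yl]-4-hydroxybut-2-en-2-yl}-1-methylcyclohexan-1-ol (CNP0362245.1), via alkenylchromium(III) species 17 (not isolated)
Conditions: CrCl2 (5 equiv), NiCl2 (2 mol%), DMSO, rt; 6 added as PhMe solution; Et3N-deactivated silica
Reagents that add atoms: none
Why: Nozaki–Hiyama–Kishi coupling: nickel-catalysed formation of the alkenylchromium(III) species with retention of the E geometry and its addition to the aldehyde tolerate the free tertiary alcohol and the alkyl bromide, and the carbinol centre (R) should be set by Felkin–Anh control from C1′ (quaternary C2′ anti to the incoming alkenyl group, methylidene carbon inside), so the union forms the bond and its stereocentre together.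

**Compound list**

1 | Danishefsky's diene, (E)-1-methoxy-3-(trimethylsilyloxy)buta-1,3-diene | CO/C=C/C(=C)O[Si](C)(C)C | starting material
2 | 3-methylbut-2-enal (prenal) | CC(C)=CC=O | starting material
3 | (1E,5S)-1-methoxy-7-methyl-5-(trimethylsilyloxy)octa-1,6-dien-3-one | CO/C=C/C(=O)C[C@H](O[Si](C)(C)C)C=C(C)C | intermediate (not isolated)
4 | (2S)-2-(2-methylprop-1-en-1-yl)-2,3-dihydro-4H-pyran-4-one | O=C1C[C@@H](C=C(C)C)OC=C1 | intermediate
5 | (2S)-4-methylidene-2-(2-methylprop-1-en-1-yl)-3,4-dihydro-2H-pyran | C=C1C[C@@H](C=C(C)C)OC=C1 | intermediate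
6 | (1R)-2,2-dimethyl-6-methylidenecyclohex-3-ene-1-carbaldehyde | C=C1CC=CC(C)(C)[C@@H]1C=O | intermediate
7 | 1,4-dioxaspiro[4.5]decane-8-carbaldehyde | O=CC1CCC2(CC1)OCCO2 | starting material
8 | 8-ethynyl-1,4-dioxaspiro[4.5]decane | C#CC1CCC2(CC1)OCCO2 | intermediate
9 | [(1E)-2-(1,4-dioxaspiro[4.5]decan-8-yl)prop-1-en-1-yl]dimethylalane | C[Al](C)/C=C(\C)C1CCC2(CC1)OCCO2 | intermediate (not isolated)
10 | 8-[(1E)-1-iodoprop-1-en-2-yl]-1,4-dioxaspiro[4.5]decane | I/C=C(\C)C1CCC2(CC1)OCCO2 | intermediate
11 | 4-[(1E)-1-iodoprop-1-en-2-yl]cyclohexan-1-one | I/C=C(\C)C1CCC(=O)CC1 | intermediate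
12 | lithium (4S)-4-[(1E)-1-iodoprop-1-en-2-yl]cyclohex-1-en-1-olate | I/C=C(\C)[C@H]1CCC(O[Li])=CC1 | intermediate (not isolated)
13 | {[(4S)-4-[(1E)-1-iodoprop-1-en-2-yl]cyclohex-1-en-1-yl]oxy}trimethylsilane | I/C=C(\C)[C@H]1CCC(O[Si](C)(C)C)=CC1 | intermediate
14 | (2R,4S)-2-bromo-4-[(1E)-1-iodoprop-1-en-2-yl]cyclohexan-1-one (trans) | I/C=C(\C)[C@H]1CCC(=O)[C@H](Br)C1 | intermediate (not isolated)
15 | (2S,4S)-2-bromo-4-[(1E)-1-iodoprop-1-en-2-yl]cyclohexan-1-one (cis) | I/C=C(\C)[C@H]1CCC(=O)[C@@H](Br)C1 | intermediate
16 | (1R,2S,4S)-2-bromo-4-[(1E)-1-iodoprop-1-en-2-yl]-1-methylcyclohexan-1-ol | I/C=C(\C)[C@H]1CC[C@@](C)(O)[C@@H](Br)C1 | intermediate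
17 | dichloro{(1E)-2-[(1S,3S,4R)-3-bromo-4-hydroxy-4-methylcyclohexyl]prop-1-en-1-yl}chromium(III) | Cl[Cr](Cl)/C=C(\C)[C@H]1CC[C@@](C)(O)[C@@H](Br)C1 | intermediate (not isolated)
18 | (1R,2S,4S)-2-bromo-4-{(2E,4R)-4-[(1R)-2,2-dimethyl-6-methylidenecyclohex-3-en-1-yl]-4-hydroxybut-2-en-2-yl}-1-methylcyclohexan-1-ol | C=C1CC=CC(C)(C)[C@@H]1[C@H](O)/C=C(\C)[C@H]1CC[C@@](C)(O)[C@@H](Br)C1 | target

**Step count and risks**

Total steps: 10. Longest linear sequence: 7 (steps 4–10, from 7); the ring-A branch (steps 1–3) joins at step 10.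

Steps most likely to fail:

Step 3. The temperature that the boat-like shift needs may also allow heterolysis of the allylic C2–O bond (formal [1,3] shift, loss of chirality transfer) or enolisation of the β,γ-unsaturated aldehyde (epimerisation at C1, drift of the exocyclic double bond into conjugation). The fallback sets out from 2 and comes back at 6; it runs the same ring contraction at the carboxylic acid oxidation level, where it should proceed far below the temperature of the aldehyde-level shift. Keck allylation of 2 with ethyl 3-[(tributylstannyl)methyl]but-3-enoate (BINOL/Ti(OiPr)4, CH2Cl2, −20 °C) would give ethyl (5S)-5-hydroxy-7-methyl-3-methylideneoct-6-enoate F1. Lactonisation (cat. Ti(OiPr)4, PhMe, 80 °C) would give (6S)-6-(2-methylprop-1-en-1-yl)-4-methylideneoxan-2-one F2. LDA with Me3SiCl/Et3N (THF, −78 °C) would give the silyl ketene acetal trimethyl{[(6S)-6-(2-methylprop-1-en-1-yl)-4-methylidene-5,6-dihydro-4H-pyran-2-yl]oxy}silane F3. As an Ireland–Claisen rearrangement of a lactone enolate (same boat-like ring contraction, same sense of chirality transfer), this should pass in PhMe at 80–110 °C into trimethylsilyl (1R)-2,2-dimethyl-6-methylidenecyclohex-3-ene-1-carboxylate F4. Aqueous work-up would give (1R)-2,2-dimethyl-6-methylidenecyclohex-3-ene-1-carboxylic acid F5, LiAlH4 would give [(1R)-2,2-dimethyl-6-methylidenecyclohex-3-en-1-yl]methanol F6, and Dess–Martin periodinane (NaHCO3) would return aldehyde 6.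

Step 8. The bromide-exchange equilibrium may not favour the cis epimer enough, and any acid-mediated enolisation would move bromine to the other α-carbon, which erodes the enantiomeric purity set in step 7. The fallback sets out from 11 and comes back at 15; it replaces enolate bromination and equilibration by a stereospecific substitution. L-Proline-catalysed α-aminoxylation of 11 with nitrosobenzene (DMF, 0 °C) would desymmetrise the ketone under catalyst control. The diastereomer (2R,4S)-4-[(1E)-1-iodoprop-1-en-2-yl]-2-[(phenylamino)oxy]cyclohexan-1-one F7 would be separated from its (2R,4R) partner. Zn/AcOH would cleave the N–O bond to (2R,4S)-2-hydroxy-4-[(1E)-1-iodoprop-1-en-2-yl]cyclohexan-1-one F8. Tf2O/2,6-lutidine (CH2Cl2, −78 °C) would give (1R,5S)-5-[(1E)-1-iodoprop-1-en-2-yl]-2-oxocyclohexyl trifluoromethanesulfonate F9. Bu4NBr (1 equiv, −40 °C) would displace the triflate with inversion (SN2 at the α-keto carbon) to give 15 as the kinetic product.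

Step 2. The titanium carbene may not engage the deactivated vinylogous-ester carbonyl cleanly, or the acid-labile cross-conjugated dienol ether may ionise or hydrolyse during isolation. The fallback sets out from 4 and comes back at 5; it is a two-stage Peterson olefination. Me3SiCH2Li/CeCl3 (THF, −78 °C; the organocerium adds 1,2) would give (2S)-2-(2-methylprop-1-en-1-yl)-4-[(trimethylsilyl)methyl]-3,4-dihydro-2H-pyran-4-ol F10 as a mixture at C4. KH (THF, 0 °C) would effect the basic syn-elimination, and the toluene extract of 5 would go directly into step 3, so that the diene ether never meets acid or silica.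

**Further compounds**

F1 | step 3 | ethyl (5S)-5-hydroxy-7-methyl-3-methylideneoct-6-enoate | CCOC(=O)CC(=C)C[C@H](O)C=C(C)C
F2 | step 3 | (6S)-6-(2-methylprop-1-en-1-yl)-4-methylideneoxan-2-one | C=C1CC(=O)O[C@H](C=C(C)C)C1
F3 | step 3 | trimethyl{[(6S)-6-(2-methylprop-1-en-1-yl)-4-methylidene-5,6-dihydro-4H-pyran-2-yl]oxy}silane | C=C1C=C(O[Si](C)(C)C)O[C@H](C=C(C)C)C1
F4 | step 3 | trimethylsilyl (1R)-2,2-dimethyl-6-methylidenecyclohex-3-ene-1-carboxylate | C=C1CC=CC(C)(C)[C@@H]1C(=O)O[Si](C)(C)C
F5 | step 3 | (1R)-2,2-dimethyl-6-methylidenecyclohex-3-ene-1-carboxylic acid | C=C1CC=CC(C)(C)[C@@H]1C(O)=O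
F6 | step 3 | [(1R)-2,2-dimethyl-6-methylidenecyclohex-3-en-1-yl]methanol | C=C1CC=CC(C)(C)[C@@H]1CO
F7 | step 8 | (2R,4S)-4-[(1E)-1-iodoprop-1-en-2-yl]-2-[(phenylamino)oxy]cyclohexan-1-one | I/C=C(\C)[C@H]1CCC(=O)[C@H](ONc2ccccc2)C1
F8 | step 8 | (2R,4S)-2-hydroxy-4-[(1E)-1-iodoprop-1-en-2-yl]cyclohexan-1-one | I/C=C(\C)[C@H]1CCC(=O)[C@H](O)C1
F9 | step 8 | (1R,5S)-5-[(1E)-1-iodoprop-1-en-2-yl]-2-oxocyclohexyl trifluoromethanesulfonate | I/C=C(\C)[C@H]1CCC(=O)[C@H](OS(=O)(=O)C(F)(F)F)C1
F10 | step 2 | (2S)-2-(2-methylprop-1-en-1-yl)-4-[(trimethylsilyl)methyl]-3,4-dihydro-2H-pyran-4-ol | C[Si](C)(C)CC1(O)C[C@@H](C=C(C)C)OC=C1
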